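## Structural features

The target is a diaryl ether of two hexasubstituted benzene rings. Ring A carries C1 CO2Me, C2 Me, C3 O-aryl, C4 OH, C5 Me and C6 OH; ring B carries C1' O-aryl, C2' CHO, C3' OH, C4' Cl, C5' Me and C6' CO2H; the only link is the oxygen between C3 and C1'. There is no stereogenic centre, so no stereocentres adjoin. The real difficulty is the ether oxygen itself: it is flanked by four ortho substituents (C2 methyl, C4 hydroxyl, C2' formyl, C6' carboxyl), which makes a direct coupling of two finished rings unattractive. The fragile groups are the C2' aldehyde (it condenses with any enolizable ketone placed on the C1' oxygen), the aryl chloride (labile to hydrogenolysis), and the C6' acid, which lies within reach of C4–OH and could lactonize to a depsidone. The two carboxyl groups must also end in different states, a methyl ester on ring A and a free acid on ring B. Ring B has the pattern of orsellinic acid with a formyl group and a chlorine added at the two positions activated by its oxygens. The key step exploits ring A: C1 and C2, with ester and methyl, are the two sp carbons of a but-2-ynoate, and C3–C6 carry oxygen at C3, C4 and C6 and methyl at C5 exactly as the dienol form of a 4-aryloxy-2-methylacetoacetate does. Ring A can therefore be grown on the C1' oxygen by a (4+2) cycloaddition and aromatization, after the ether bond has been made at an sp3 carbon.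

## Logic of the disconnections

**17 from 16.** The two benzyl–oxygen bonds on ring B (C3' ether, C6' ester) are cut. One kind of group then masks both acidic functions of ring B, and a Lewis acid removes it without hydrogen, so chloride and aldehyde are not endangered. The gain is an end game of one operation. The forward step must spare the ring A methyl ester and must not close the C6' acid onto C4–OH.

**16 from 12 and 13 (through 14 and 15).** The C2–C3 and C1–C6 bonds of ring A are cut, together with the acetal that 15 still carries. A whole hexasubstituted ring disappears, and the crowded diaryl ether becomes the enol ether of an open chain. The forward step must give one orientation (ester next to C6), must tolerate heat, and must aromatize by loss of methanol only.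

**12 from 10 (through 11).** The two O–Si bonds are cut, which returns the diene to a β-keto ester. The forward steps must silylate first the enol between the two carbonyls and then, after deprotonation at the aryloxy-bearing CH2, the ester oxygen. The base must leave the ring B methyl group and the neighbouring ester alone.

**10 from 6 and 9.** The bond between the C1' oxygen and the sp3 carbon that becomes C3 is cut. A Williamson alkylation replaces a diaryl ether coupling, and the molecule falls into a ring B phenol and a four-carbon chain holding C3–C6 and the C5 methyl. The forward step requires a masked C2' aldehyde and a phenoxide that reacts faster than the enolate of 9.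

**9 from 7 (through 8).** The C–Br bond is cut. The forward bromination must end at the terminal carbon, which equilibration should secure.

**6 from 5.** The two acetal C–O bonds are cut. The forward step must acetalize an aldehyde flanked by two oxygen substituents under acid that the benzyl groups tolerate.

**5 from 4.** The C4'–Cl bond is cut. Every other ring position is filled, so the chlorination has a single site.

**4 from 2 (through 3).** The bond from C2' to the formyl carbon is cut. The forward formylation must go between the free hydroxyl and the benzyl ether, not next to the methyl group, which calls for a reagent delivered by the phenoxide.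

**2 from 1.** The two O–benzyl bonds are cut. The forward alkylation must leave the chelated hydroxyl, the future ether oxygen, free.

## Other disconnections considered

**Alternative 1:** Ring B is cut at C4'–C5' and C2'–C3'.
- Forward key step: the pyranone benzyl 4-[2,4-bis(benzyloxy)-5-(methoxycarbonyl)-3,6-dimethylphenoxy]-6-methyl-2-oxo-2H-pyran-5-carboxylate A1 would act as an electron-poor diene toward 2-chloro-1,1-dimethoxyethene A2. The chlorine-bearing nucleophilic carbon of A2 would bond to C6 of A1 (future C5') and the acetal carbon to C3 (future C2'). Loss of CO2 and then of methanol would give benzyl 2-[2,4-bis(benzyloxy)-5-(methoxycarbonyl)-3,6-dimethylphenoxy]-5-chloro-4-methoxy-6-methylbenzoate A3.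
- In its favour: chlorine, methyl, ester and ether are placed by the polarity of the partners, with no electrophilic chlorination. The ether bond is again made on a non-aromatic carbon, by addition–elimination of the ring A phenol methyl 2,4-bis(benzyloxy)-5-hydroxy-3,6-dimethylbenzoate A4 at C4 of a pyranone.
- Against it here: A3 lacks the C2' formyl carbon and has a methyl ether at C3', so a formylation between two oxygen substituents and an O-demethylation must follow before debenzylation. A4 is itself a fully substituted phenol needing its own synthesis. The aryloxy donor at C4 and the methyl at C6 of A1 both slow an inverse-demand addition, and A2 is a modest, heat-sensitive dienophile.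
- Comparison: both plans avoid joining two finished hexasubstituted rings, and both fix regiochemistry by matched polarization, so on mechanism they are equals. Alternative 1 is the better on the placing of chlorine. On step economy the chosen plan should be shorter, because ring A there costs only 7 and 13 and one step follows the key step, against at least three here plus the synthesis of A4.

**Alternative 2:** Ring B is cut at C2'–C3', C1'–C6' and C3'–C4'.
- Forward key step: 4-chloro-3-methylcyclobut-2-en-1-one A5 would be heated with the aryloxyalkyne methyl 2,4-bis(benzyloxy)-5-{[3-(tert-butyldimethylsilyloxy)prop-1-yn-1-yl]oxy}-3,6-dimethylbenzoate A6. A5 would open to a vinylketene, which adds (2+2) to the alkyne; a second four-electron opening and a six-electron closure, then tautomerization, would give the phenol methyl 2,4-bis(benzyloxy)-5-[2-({tert-butyldimethylsilyloxy}methyl)-4-chloro-3-hydroxy-5-methylphenoxy]-3,6-dimethylbenzoate A7.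
- In its favour: one reagent-free thermal operation builds ring B with the C3' hydroxyl free, chlorine and methyl in place and the ether oxygen at C1'. The polarization of the ynol ether dictates the orientation.
- Against it here: A7 has hydrogen at C6', so the carboxyl must be introduced later between the ether and the methyl group, in the presence of the ring A methyl ester. C2' arrives as a silyloxymethyl group that needs deprotection and oxidation. A5 is sensitive and not an article of commerce. A6 requires an aryl ynol ether made from the hindered phenol A4 with strong base, which threatens the ester of ring A, and aryl ynol ethers are less electron-rich than the alkyl or silyl ones usually used.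
- Comparison: on mechanism the pericyclic cascade is the equal of the cycloaddition–aromatization, and it is the better on atom economy and on leaving the new phenol unprotected. On structure it delivers a less complete ring B (no C6' carboxyl, wrong oxidation level at C2'). On step economy it is clearly longer.

**Alternative 3:** The C1'–O ether bond and the bond from C2' to its exocyclic carbon are cut.
- Forward key step: CsF would release the aryne from 4-chloro-3-methoxy-5-methyl-2-(trimethylsilyl)phenyl trifluoromethanesulfonate A8 under CO2. The caesium phenoxide of A4 would add at C1', remote from the methoxy group, and the C2' aryl anion would be trapped by CO2 to give 2-[2,4-bis(benzyloxy)-5-(methoxycarbonyl)-3,6-dimethylphenoxy]-5-chloro-6-methoxy-4-methylbenzoic acid A9.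
- In its favour: it is the most convergent plan, since both rings arrive fully formed. The hindered ether bond is made by an aryne, which ortho substituents slow little, and two bonds form in one operation. The site of attack is set by the inductive effect of the methoxy group.
- Against it here: A9 has the new carboxyl at C2', where the target has an aldehyde, and hydrogen at C6', where the target has the acid. A reduction to the aldehyde level, a separate carboxylation of C6' and a demethylation at C3' are therefore still needed. The aryl anion may be protonated, or the phenoxide carbonated at oxygen, before the three components meet. A8 is a pentasubstituted arene with a multistep synthesis of its own.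
- Comparison: on convergence and on directness of ether formation alternative 3 is the better. On regiocontrol the two plans are equal. On step economy the chosen plan should win, with one step after the key step against five or more.

Key step: step 9

Remark on the chemistry: the ring B acid is carried as a benzyl ester, so that one alkylation masks the acid and the C3' oxygen, acid-catalysed acetalization is tolerated, and one Lewis acid frees both at the end. The stereogenic carbons met on the way (C2 of 9 and 10, C3 and C6 of 14) are racemic and are erased before the achiral target.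

## Route

Step 1
Reactants: 1 2,4-dihydroxy-6-methylbenzoic acid (orsellinic acid)
Product: 2 benzyl 4-(benzyloxy)-2-hydroxy-6-methylbenzoate
Conditions: BnBr (2.1 equiv), K2CO3 (2.2 equiv), DMF, 0 °C to rt
Reagents that add atoms: benzyl bromide, BrCc1ccccc1
Why: O-Alkylation of the carboxylate and Williamson etherification of the 4-hydroxyl, the more acidic and non-chelated phenol; the 2-hydroxyl is hydrogen-bonded to the ester carbonyl and should stay free when the bromide is limited to two equivalents.

Step 2
Reactants: 2 benzyl 4-(benzyloxy)-2-hydroxy-6-methylbenzoate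
Product: 4 benzyl 4-(benzyloxy)-3-formyl-2-hydroxy-6-methylbenzoate, via hydroxymethyl phenol 3 (not isolated)
Conditions: MgCl2, Et3N, (CH2O)n, MeCN, reflux; 1 M HCl work-up
Reagents that add atoms: paraformaldehyde (formaldehyde), C=O
Why: Magnesium-mediated ortho-formylation (Casnati–Skattebøl): the magnesium phenoxide delivers formaldehyde to C3, the only free position ortho to the hydroxyl, giving 3, which a second formaldehyde oxidizes by hydride transfer. C5 is not ortho to a free hydroxyl and should not react.

Step 3
Reactants: 4 benzyl 4-(benzyloxy)-3-formyl-2-hydroxy-6-methylbenzoate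
Product: 5 benzyl 4-(benzyloxy)-5-chloro-3-formyl-2-hydroxy-6-methylbenzoate
Conditions: SO2Cl2 (1.05 equiv), CH2Cl2, 0 °C to rt, dark
Reagents that add atoms: sulfuryl chloride, O=S(=O)(Cl)Cl
Why: Electrophilic aromatic chlorination at C5, the single open position of the ring, para to the free hydroxyl and ortho to the benzyloxy group; the unactivated benzyl rings and the aldehyde should be inert under ionic conditions.

Step 4
Reactants: 5 benzyl 4-(benzyloxy)-5-chloro-3-formyl-2-hydroxy-6-methylbenzoate
Product: 6 benzyl 4-(benzyloxy)-5-chloro-3-(1,3-dioxolan-2-yl)-2-hydroxy-6-methylbenzoate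
Conditions: HOCH2CH2OH (5 equiv), p-TsOH·H2O (cat.), PhMe, reflux, Dean–Stark; Et3N quench
Reagents that add atoms: ethylene glycol, OCCO
Why: Acid-catalysed acetalization driven by azeotropic removal of water; the benzyl ether and the doubly ortho-substituted benzyl ester tolerate the acid. The acetal is needed because a free C2' aldehyde would condense with the aryloxy ketone under the bases of steps 6 and 8 (benzofuran formation).

Step 5
Reactants: 7 methyl 2-methyl-3-oxobutanoate
Product: 9 methyl 4-bromo-2-methyl-3-oxobutanoate, via 2-bromo keto ester 8 (not isolated)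
Conditions: Br2 (1.0 equiv), CHCl3, 0 °C to rt, 16 h; N2 purge
Reagents that add atoms: bromine, BrBr
Why: α-Bromination of the β-keto ester occurs first at C2 to give 8, and the HBr set free equilibrates the bromine to the terminal C4, the thermodynamic isomer; this bromination–isomerization is the usual entry to 4-bromo-2-alkylacetoacetates.

Step 6
Reactants: 6 benzyl 4-(benzyloxy)-5-chloro-3-(1,3-dioxolan-2-yl)-2-hydroxy-6-methylbenzoate; 9 methyl 4-bromo-2-methyl-3-oxobutanoate
Product: 10 benzyl 4-(benzyloxy)-5-chloro-3-(1,3-dioxolan-2-yl)-2-(4-methoxy-3-methyl-2,4-dioxobutoxy)-6-methylbenzoate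
Conditions: K2CO3 (2.5 equiv), 9 (1.3 equiv, slow addition), acetone, rt to 45 °C
Reagents that add atoms: none
Why: Williamson alkylation of the phenoxide by a primary α-bromo ketone, a very reactive SN2 electrophile, forms the C1'–O bond at an sp3 carbon; the tertiary enolate of 9 is the poorer nucleophile. The product rests as its C2 enolate, which blocks enolization toward the aryloxy CH2 and hence Dieckmann-type attack on the neighbouring ester.

Step 7
Reactants: 10 benzyl 4-(benzyloxy)-5-chloro-3-(1,3-dioxolan-2-yl)-2-(4-methoxy-3-methyl-2,4-dioxobutoxy)-6-methylbenzoate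
Product: 11 benzyl 4-(benzyloxy)-5-chloro-3-(1,3-dioxolan-2-yl)-2-{[4-methoxy-3-methyl-4-oxo-2-(trimethylsilyloxy)but-2-en-1-yl]oxy}-6-methylbenzoate
Conditions: Me3SiCl (1.5 equiv), Et3N (1.6 equiv), PhMe, rt, 48 h; filtration under N2
Reagents that add atoms: chlorotrimethylsilane, C[Si](C)(C)Cl
Why: O-Silylation of the enol between the two carbonyls, the standard first stage in the preparation of 1,3-bis(silyloxy)dienes from β-keto esters; the stereocentre of 10 disappears, and the E/Z mixture converges in step 8.

Step 8
Reactants: 11 benzyl 4-(benzyloxy)-5-chloro-3-(1,3-dioxolan-2-yl)-2-{[4-methoxy-3-methyl-4-oxo-2-(trimethylsilyloxy)but-2-en-1-yl]oxy}-6-methylbenzoate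
Product: 12 benzyl 4-(benzyloxy)-5-chloro-3-(1,3-dioxolan-2-yl)-2-{[(1Z,3Z)-4-methoxy-3-methyl-2,4-bis(trimethylsilyloxy)buta-1,3-dien-1-yl]oxy}-6-methylbenzoate
Conditions: LiN(iPr)2 (1.05 equiv), THF, −78 °C; Me3SiCl, −78 to 0 °C; hexane, filtration; used crude
Reagents that add atoms: chlorotrimethylsilane, C[Si](C)(C)Cl
Why: Vinylogous (γ) deprotonation of the silyloxy enoate and O-silylation of the dienolate give the ketene acetal. The γ-CH2 is activated by the enoate and the aryloxy group and should be well more acidic than the ring B benzylic methyl, so a slight excess of base at −78 °C should take it selectively; the twisted, doubly ortho-substituted benzoate is not expected to be attacked at that temperature.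

Step 9
Reactants: 12 benzyl 4-(benzyloxy)-5-chloro-3-(1,3-dioxolan-2-yl)-2-{[(1Z,3Z)-4-methoxy-3-methyl-2,4-bis(trimethylsilyloxy)buta-1,3-dien-1-yl]oxy}-6-methylbenzoate; 13 methyl but-2-ynoate
Product: 16 benzyl 4-(benzyloxy)-5-chloro-2-[2,4-dihydroxy-5-(methoxycarbonyl)-3,6-dimethylphenoxy]-3-formyl-6-methylbenzoate, via cyclohexadiene cycloadduct 14 (not isolated), via dioxolane resorcinol 15 (not isolated)
Conditions: 13 (4 equiv), PhMe, 120 °C, sealed tube; then 1 M HCl, THF, rt
Reagents that add atoms: water, O
Why: This is a normal-demand (4+2) cycloaddition of an electron-rich 1-methoxy-1,3-bis(trimethylsilyloxy)diene with an alkynoate, the known route from such dienes to 2,4-dihydroxybenzoates, here with an aryloxy group on the diene terminus. Ring A is closed by an intermolecular, concerted but asynchronous cycloaddition that forms C2–C3 and C1–C6 and gives the cyclohexa-1,4-diene 14. Orientation is the selectivity that matters: C3 is the most nucleophilic diene carbon, fed by the C4 silyloxy group and the vinylogous ketene acetal, and it bonds to the methyl-bearing β-carbon of 13, so the ester ends next to C6. The linear alkyne is a sterically undemanding partner for the fully substituted diene, and the (3Z) enol ether keeps the aryloxy group on the outside of the s-cis diene. C6 of 14 has no hydrogen, so the only way to an arene is hydrolysis of the methyl silyl ketal to the C6 ketone with loss of methanol and enolization through the C3 hydrogen; this retains the aryloxy group and gives 15 with both hydroxyls free. The same aqueous acid then hydrolyses the electron-rich aryl dioxolane, which is no longer needed once the basic steps are past, to give 16. No stereocentre remains, because the two sp3 carbons of 14 become planar on aromatization.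

Step 10
Reactants: 16 benzyl 4-(benzyloxy)-5-chloro-2-[2,4-dihydroxy-5-(methoxycarbonyl)-3,6-dimethylphenoxy]-3-formyl-6-methylbenzoate
Product: 17 3-chloro-6-[2,4-dihydroxy-5-(methoxycarbonyl)-3,6-dimethylphenoxy]-5-formyl-4-hydroxy-2-methylbenzoic acid
Conditions: BCl3 (1 M in CH2Cl2, excess), C6HMe5, CH2Cl2, −78 to 0 °C; aqueous work-up
Reagents that add atoms: none
Why: Lewis acid cleavage of the benzyl ether (helped by chelation of boron between the C3' oxygen and the formyl group) and of the benzyl ester, with pentamethylbenzene as a non-basic trap for the benzyl cation. Aryl chloride, aldehyde and methyl ester are expected to survive at low temperature, and water hydrolyses the boron esters.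

## Compound list

1 | 2,4-dihydroxy-6-methylbenzoic acid (orsellinic acid) | Cc1cc(O)cc(O)c1C(=O)O | starting material
2 | benzyl 4-(benzyloxy)-2-hydroxy-6-methylbenzoate | Cc1cc(OCc2ccccc2)cc(O)c1C(=O)OCc1ccccc1 | intermediate
3 | benzyl 4-(benzyloxy)-2-hydroxy-3-(hydroxymethyl)-6-methylbenzoate (not isolated) | Cc1cc(OCc2ccccc2)c(CO)c(O)c1C(=O)OCc1ccccc1 | intermediate
4 | benzyl 4-(benzyloxy)-3-formyl-2-hydroxy-6-methylbenzoate | Cc1cc(OCc2ccccc2)c(C=O)c(O)c1C(=O)OCc1ccccc1 | intermediate
5 | benzyl 4-(benzyloxy)-5-chloro-3-formyl-2-hydroxy-6-methylbenzoate | Cc1c(Cl)c(OCc2ccccc2)c(C=O)c(O)c1C(=O)OCc1ccccc1 | intermediate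
6 | benzyl 4-(benzyloxy)-5-chloro-3-(1,3-dioxolan-2-yl)-2-hydroxy-6-methylbenzoate | Cc1c(Cl)c(OCc2ccccc2)c(C2OCCO2)c(O)c1C(=O)OCc1ccccc1 | intermediate
7 | methyl 2-methyl-3-oxobutanoate (racemic) | CC(=O)C(C)C(=O)OC | starting material
8 | methyl 2-bromo-2-methyl-3-oxobutanoate (racemic, not isolated) | CC(=O)C(C)(Br)C(=O)OC | intermediate
9 | methyl 4-bromo-2-methyl-3-oxobutanoate (racemic) | COC(=O)C(C)C(=O)CBr | intermediate
10 | benzyl 4-(benzyloxy)-5-chloro-3-(1,3-dioxolan-2-yl)-2-(4-methoxy-3-methyl-2,4-dioxobutoxy)-6-methylbenzoate (racemic) | COC(=O)C(C)C(=O)COc1c(C2OCCO2)c(OCc2ccccc2)c(Cl)c(C)c1C(=O)OCc1ccccc1 | intermediate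
11 | benzyl 4-(benzyloxy)-5-chloro-3-(1,3-dioxolan-2-yl)-2-{[4-methoxy-3-methyl-4-oxo-2-(trimethylsilyloxy)but-2-en-1-yl]oxy}-6-methylbenzoate (E/Z mixture) | COC(=O)C(C)=C(O[Si](C)(C)C)COc1c(C2OCCO2)c(OCc2ccccc2)c(Cl)c(C)c1C(=O)OCc1ccccc1 | intermediate
12 | benzyl 4-(benzyloxy)-5-chloro-3-(1,3-dioxolan-2-yl)-2-{[(1Z,3Z)-4-methoxy-3-methyl-2,4-bis(trimethylsilyloxy)buta-1,3-dien-1-yl]oxy}-6-methylbenzoate | CO/C(O[Si](C)(C)C)=C(C)/C(O[Si](C)(C)C)=C/Oc1c(C2OCCO2)c(OCc2ccccc2)c(Cl)c(C)c1C(=O)OCc1ccccc1 | intermediate
13 | methyl but-2-ynoate | CC#CC(=O)OC | starting material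
14 | benzyl 4-(benzyloxy)-5-chloro-3-(1,3-dioxolan-2-yl)-2-{[4-methoxy-5-(methoxycarbonyl)-3,6-dimethyl-2,4-bis(trimethylsilyloxy)cyclohexa-2,5-dien-1-yl]oxy}-6-methylbenzoate (mixture of stereoisomers, not isolated) | COC(=O)C1=C(C)C(Oc2c(C3OCCO3)c(OCc3ccccc3)c(Cl)c(C)c2C(=O)OCc2ccccc2)C(O[Si](C)(C)C)=C(C)C1(OC)O[Si](C)(C)C | intermediate
15 | benzyl 4-(benzyloxy)-5-chloro-2-[2,4-dihydroxy-5-(methoxycarbonyl)-3,6-dimethylphenoxy]-3-(1,3-dioxolan-2-yl)-6-methylbenzoate (not isolated) | COC(=O)c1c(C)c(Oc2c(C3OCCO3)c(OCc3ccccc3)c(Cl)c(C)c2C(=O)OCc2ccccc2)c(O)c(C)c1O | intermediate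
16 | benzyl 4-(benzyloxy)-5-chloro-2-[2,4-dihydroxy-5-(methoxycarbonyl)-3,6-dimethylphenoxy]-3-formyl-6-methylbenzoate | COC(=O)c1c(C)c(Oc2c(C=O)c(OCc3ccccc3)c(Cl)c(C)c2C(=O)OCc2ccccc2)c(O)c(C)c1O | intermediate
17 | 3-chloro-6-[2,4-dihydroxy-5-(methoxycarbonyl)-3,6-dimethylphenoxy]-5-formyl-4-hydroxy-2-methylbenzoic acid | COC(=O)c1c(C)c(Oc2c(C=O)c(O)c(Cl)c(C)c2C(=O)O)c(O)c(C)c1O | target

## Step count and risks

Total step count: 10 steps. Longest linear sequence: 9 steps (1 to 17 through steps 1–4 and 6–10); step 5 is a one-step side branch.

Least certain steps and fallbacks: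

**Step 9 (key step).** The cycloaddition of the fully substituted diene with the weakly activated internal alkynoate may be slower than thermal degradation of 12 (silyl migration from oxygen to carbon, or hydrolysis back to 10). The ketal of 14 may also lose trimethylsilanol in place of methanol, leaving a methyl ether at C6. The fallback sets out from 12 and uses the more reactive allenic ester methyl buta-2,3-dienoate (purchased, C=C=CC(=O)OC) in toluene at 60–80 °C. It should add at its conjugated double bond with the same orientation to give the exocyclic methylene adduct benzyl 4-(benzyloxy)-5-chloro-3-(1,3-dioxolan-2-yl)-2-{[4-methoxy-5-(methoxycarbonyl)-3-methyl-6-methylidene-2,4-bis(trimethylsilyloxy)cyclohex-2-en-1-yl]oxy}-6-methylbenzoate F1. Aqueous HCl in THF would then remove methanol, the silyl groups and the acetal, the exocyclic double bond moving into the ring on aromatization, and the sequence comes back to the route at 16.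

**Step 2.** The formylation may stall, because the phenoxide is chelated to the ester and C3 lies between two oxygen substituents; the hydroxymethyl stage or its methoxymethyl ethers could then accumulate. The fallback sets out from 1.
- BnBr and KHCO3 in DMF would give benzyl 2,4-dihydroxy-6-methylbenzoate F2.
- Rieche formylation (Cl2CHOMe, TiCl4, CH2Cl2, −20 °C), directed by titanium chelation to the position between the two hydroxyls, would give benzyl 3-formyl-2,4-dihydroxy-6-methylbenzoate F3.
- SO2Cl2 would chlorinate the last open position to give benzyl 5-chloro-3-formyl-2,4-dihydroxy-6-methylbenzoate F4.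
- One equivalent of BnBr with K2CO3 should then alkylate the more acidic 4-hydroxyl (para to the ester, ortho to chlorine) and return to the route at 5. The weak point of this detour is the selectivity of that last alkylation.

**Step 6.** Base-induced self-condensation or cyclization of 9 may compete with O-alkylation of the hindered, chelated phenoxide. The fallback sets out from 6. Methyl bromoacetate and K2CO3 in acetone would give benzyl 4-(benzyloxy)-5-chloro-3-(1,3-dioxolan-2-yl)-2-(2-methoxy-2-oxoethoxy)-6-methylbenzoate F5. A crossed Claisen condensation with the lithium enolate of methyl propanoate (2.2 equiv, from LiN(iPr)2, THF, −78 °C) at the unhindered aliphatic ester would then return to the route at 10 and make step 5 unnecessary.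

**Step 10.** The Lewis acid may over-react, by cleavage of the ring A methyl ester through its boron chelate or by closure of the freed C6' acid onto C4–OH. The fallback sets out from 15, which would be isolated by ending step 9 with Bu4NF and AcOH in THF at 0 °C in place of aqueous HCl, so that the acetal is kept. Hydrogenolysis (H2, Pd/C, EtOAc, short reaction time, no base) would remove both benzyl groups while the acetal shields the aldehyde from reduction, giving 3-chloro-6-[2,4-dihydroxy-5-(methoxycarbonyl)-3,6-dimethylphenoxy]-5-(1,3-dioxolan-2-yl)-4-hydroxy-2-methylbenzoic acid F6. 1 M HCl in THF would then release the aldehyde and return to the route at 17. The hazard of this detour is slow hydrogenolysis of the C–Cl bond, which the neutral medium should limit.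

## Further compounds

F1 | step 9 | benzyl 4-(benzyloxy)-5-chloro-3-(1,3-dioxolan-2-yl)-2-{[4-methoxy-5-(methoxycarbonyl)-3-methyl-6-methylidene-2,4-bis(trimethylsilyloxy)cyclohex-2-en-1-yl]oxy}-6-methylbenzoate (mixture of stereoisomers) | COC(=O)C1C(=C)C(Oc2c(C3OCCO3)c(OCc3ccccc3)c(Cl)c(C)c2C(=O)OCc2ccccc2)C(O[Si](C)(C)C)=C(C)C1(OC)O[Si](C)(C)C
F2 | step 2 | benzyl 2,4-dihydroxy-6-methylbenzoate | Cc1cc(O)cc(O)c1C(=O)OCc1ccccc1
F3 | step 2 | benzyl 3-formyl-2,4-dihydroxy-6-methylbenzoate | Cc1cc(O)c(C=O)c(O)c1C(=O)OCc1ccccc1
F4 | step 2 | benzyl 5-chloro-3-formyl-2,4-dihydroxy-6-methylbenzoate | Cc1c(Cl)c(O)c(C=O)c(O)c1C(=O)OCc1ccccc1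
F5 | step 6 | benzyl 4-(benzyloxy)-5-chloro-3-(1,3-dioxolan-2-yl)-2-(2-methoxy-2-oxoethoxy)-6-methylbenzoate | COC(=O)COc1c(C2OCCO2)c(OCc2ccccc2)c(Cl)c(C)c1C(=O)OCc1ccccc1
F6 | step 10 | 3-chloro-6-[2,4-dihydroxy-5-(methoxycarbonyl)-3,6-dimethylphenoxy]-5-(1,3-dioxolan-2-yl)-4-hydroxy-2-methylbenzoic acid | COC(=O)c1c(C)c(Oc2c(C3OCCO3)c(O)c(Cl)c(C)c2C(=O)O)c(O)c(C)c1O
A1 | alternative 1 | benzyl 4-[2,4-bis(benzyloxy)-5-(methoxycarbonyl)-3,6-dimethylphenoxy]-6-methyl-2-oxo-2H-pyran-5-carboxylate | Cc1oc(=O)cc(Oc2c(C)c(C(=O)OC)c(OCc3ccccc3)c(C)c2OCc2ccccc2)c1C(=O)OCc1ccccc1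
A2 | alternative 1 | 2-chloro-1,1-dimethoxyethene | COC(OC)=CCl
A3 | alternative 1 | benzyl 2-[2,4-bis(benzyloxy)-5-(methoxycarbonyl)-3,6-dimethylphenoxy]-5-chloro-4-methoxy-6-methylbenzoate | COc1c(Cl)c(C)c(C(=O)OCc2ccccc2)c(Oc2c(C)c(C(=O)OC)c(OCc3ccccc3)c(C)c2OCc2ccccc2)c1
A4 | alternative 1 | methyl 2,4-bis(benzyloxy)-5-hydroxy-3,6-dimethylbenzoate | COC(=O)c1c(C)c(O)c(OCc2ccccc2)c(C)c1OCc1ccccc1
A5 | alternative 2 | 4-chloro-3-methylcyclobut-2-en-1-one (racemic) | CC1=CC(=O)C1Cl
A6 | alternative 2 | methyl 2,4-bis(benzyloxy)-5-{[3-(tert-butyldimethylsilyloxy)prop-1-yn-1-yl]oxy}-3,6-dimethylbenzoate | COC(=O)c1c(C)c(OC#CCO[Si](C)(C)C(C)(C)C)c(OCc2ccccc2)c(C)c1OCc1ccccc1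
A7 | alternative 2 | methyl 2,4-bis(benzyloxy)-5-[2-({tert-butyldimethylsilyloxy}methyl)-4-chloro-3-hydroxy-5-methylphenoxy]-3,6-dimethylbenzoate | COC(=O)c1c(C)c(Oc2cc(C)c(Cl)c(O)c2CO[Si](C)(C)C(C)(C)C)c(OCc2ccccc2)c(C)c1OCc1ccccc1
A8 | alternative 3 | 4-chloro-3-methoxy-5-methyl-2-(trimethylsilyl)phenyl trifluoromethanesulfonate | COc1c(Cl)c(C)cc(OS(=O)(=O)C(F)(F)F)c1[Si](C)(C)C
A9 | alternative 3 | 2-[2,4-bis(benzyloxy)-5-(methoxycarbonyl)-3,6-dimethylphenoxy]-5-chloro-6-methoxy-4-methylbenzoic acid | COC(=O)c1c(C)c(Oc2cc(C)c(Cl)c(OC)c2C(=O)O)c(OCc2ccccc2)c(C)c1OCc1ccccc1
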